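**Retrosynthetic overview**
1. Target 15 comes from its 7-O-benzyl ether 14 by hydrogenolysis; the benzyl group keeps the 7-oxygen distinct from the three ring-A methyl ethers throughout.
2. Flavone 14 is cut at C4a–C4, C4–C3 and O1–C2 into ortho-iodophenol 9, carbon monoxide 11 and 4-ethynylanisole 10, joined in one palladium-catalysed carbonylative alkyne annulation.
3. Feature: ring A carries oxygen on C5, C6, C7, C8 and C8a, so C4a is its only oxygen-free carbon. The iodine can therefore sit only there, next to the C8a hydroxyl, and the C4 carbonyl can be delivered as CO between C4a and the C3≡C2 alkyne.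
4. Iodophenol 9 comes from 2,6-dimethoxyphenol 1: O-benzylation, symmetric dibromination, conversion of one bromine to OH (Li/B/oxidation) and the other to OMe (CuBr/NaOMe), then iodination of the last ring C–H.
5. Ring order: ring A (from 1) and ring B (from 10) are bought; ring C, the pyranone, is the only ring formed and closes in step 6.

Key step: step 6

Remark: enaminone 13 is drawn as the E isomer; its double-bond geometry is lost on ring closure and has no bearing on the outcome.

**Route**

Step 1
Reactants: 1 2,6-dimethoxyphenol; 2 benzyl bromide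
Product: 3 2-(benzyloxy)-1,3-dimethoxybenzene
Conditions: K2CO3, DMF, 60 °C
Reagents that add atoms: none
Why: Williamson ether synthesis; the phenoxide of 1, although flanked by two methoxy groups, should displace bromide from the unhindered benzylic carbon by SN2.

Step 2
Reactants: 3 2-(benzyloxy)-1,3-dimethoxybenzene
Product: 4 3-(benzyloxy)-1,5-dibromo-2,4-dimethoxybenzene
Conditions: NBS (2.1 equiv), MeCN, 0 °C → 40 °C, dark
Reagents that add atoms: N-bromosuccinimide, O=C1CCC(=O)N1Br
Why: Electrophilic aromatic bromination; C4 and C6 of 3 are each ortho to one methoxy group and para to the other, whereas C5 is only para to the twisted central benzyloxy group, so both bromines should enter at the two equivalent positions and give a C2v-symmetric dibromide.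

Step 3
Reactants: 4 3-(benzyloxy)-1,5-dibromo-2,4-dimethoxybenzene
Product: 7 3-(benzyloxy)-5-bromo-2,4-dimethoxyphenol, via aryllithium 5 (not isolated), via dimethyl arylboronate 6 (not isolated)
Conditions: n-BuLi (1.0 equiv), THF, −78 °C; B(OMe)3, −78 °C → rt; AcOH, 30% H2O2, 0 °C → rt
Reagents that add atoms: hydrogen peroxide, OO
Why: Bromine–lithium exchange, borylation and boronate oxidation (1,2-aryl shift from boron to oxygen); the two bromines of 4 are equivalent, so one equivalent of n-BuLi at low temperature should exchange only one and no regiochemical question arises.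

Step 4
Reactants: 7 3-(benzyloxy)-5-bromo-2,4-dimethoxyphenol
Product: 8 3-(benzyloxy)-2,4,5-trimethoxyphenol
Conditions: NaOMe (25% in MeOH, 6 equiv), CuBr (0.3 equiv), DMF, 110 °C, Ar; then aq HCl
Reagents that add atoms: sodium methoxide, C[O-].[Na+]
Why: Ullmann-type copper-mediated methoxylation of an aryl bromide; a free phenol is tolerated as its sodium phenoxide, and the bromine is meta to that phenoxide, so it is not deactivated by direct conjugation.

Step 5
Reactants: 8 3-(benzyloxy)-2,4,5-trimethoxyphenol
Product: 9 3-(benzyloxy)-6-iodo-2,4,5-trimethoxyphenol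
Conditions: NIS (1.05 equiv), MeCN, −20 → 0 °C, dark
Reagents that add atoms: N-iodosuccinimide, O=C1CCC(=O)N1I
Why: Electrophilic aromatic iodination; C6 is the only ring carbon still bearing hydrogen and is ortho to the hydroxyl, ortho to a methoxy group and para to the benzyloxy group, so mild acid-free iodination should occur there.

Step 6
Reactants: 9 3-(benzyloxy)-6-iodo-2,4,5-trimethoxyphenol; 10 4-ethynylanisole; 11 carbon monoxide
Product: 14 7-(benzyloxy)-5,6,8-trimethoxy-2-(4-methoxyphenyl)-4H-chromen-4-one, via alkynyl ketone 12 (not isolated), via diethylamino enone 13 (not isolated)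
Conditions: PdCl2(PPh3)2 (5 mol %), CO (20 bar), Et2NH, 120 °C, autoclave
Reagents that add atoms: none
Why: PdCl2(PPh3)2 is reduced in the amine to zerovalent palladium, which adds oxidatively to the C4a–I bond of 9; the resulting arylpalladium iodide takes up CO to an aroylpalladium species, which meets the acetylide formed from 10 and Et2NH, and reductive elimination releases the ortho-hydroxyaryl alkynyl ketone 12 (bonds C4a–C4 and C4–C3). The closest known reaction type is the palladium-catalysed carbonylative Sonogashira coupling of ortho-iodophenols with terminal arylacetylenes and CO in a secondary amine, which gives flavones in one operation. Ring C closes in the same flask: Et2NH adds to the ynone to give the β-amino enone 13, and the C8a hydroxyl then attacks C2 and expels the amine, an addition–elimination equivalent to a 6-endo-dig oxa-Michael closure that forms O1–C2. No stereocentre is created. The step needs CO insertion to outrun direct aryl–alkyne coupling (which would end in a benzofuran) and six-membered closure to outrun 5-exo closure to an aurone; the two ortho substituents beside the palladium-bearing carbon and the CO pressure favour acyl formation before alkyne transfer, and the secondary amine routes the ynone through the enaminone, which is electrophilic only at C2. Because every other ring-A carbon bears oxygen, the iodide can only be on C4a and the annulation has a single possible regiochemistry.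

Step 7
Reactants: 14 7-(benzyloxy)-5,6,8-trimethoxy-2-(4-methoxyphenyl)-4H-chromen-4-one
Product: 15 7-hydroxy-5,6,8-trimethoxy-2-(4-methoxyphenyl)-4H-chromen-4-one (7-hydroxy-4',5,6,8-tetramethoxyflavone)
Conditions: H2 (1 atm), 10% Pd/C, EtOAc–MeOH, rt
Reagents that add atoms: none
Why: Catalytic hydrogenolysis of a benzyl aryl ether; the methyl ethers are inert and the C2–C3 double bond of the pyranone, a vinylogous ester conjugated to two arenes, should survive brief exposure at atmospheric pressure.

**Compound list**
1 | 2,6-dimethoxyphenol | COc1cccc(OC)c1O | starting material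
2 | benzyl bromide | BrCc1ccccc1 | starting material
3 | 2-(benzyloxy)-1,3-dimethoxybenzene | COc1cccc(OC)c1OCc1ccccc1 | intermediate
4 | 3-(benzyloxy)-1,5-dibromo-2,4-dimethoxybenzene | COc1c(Br)cc(Br)c(OC)c1OCc1ccccc1 | intermediate
5 | [3-(benzyloxy)-5-bromo-2,4-dimethoxyphenyl]lithium | [Li]c1cc(Br)c(OC)c(OCc2ccccc2)c1OC | intermediate
6 | dimethyl [3-(benzyloxy)-5-bromo-2,4-dimethoxyphenyl]boronate | COB(OC)c1cc(Br)c(OC)c(OCc2ccccc2)c1OC | intermediate
7 | 3-(benzyloxy)-5-bromo-2,4-dimethoxyphenol | Oc1cc(Br)c(OC)c(OCc2ccccc2)c1OC | intermediate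
8 | 3-(benzyloxy)-2,4,5-trimethoxyphenol | COc1cc(O)c(OC)c(OCc2ccccc2)c1OC | intermediate
9 | 3-(benzyloxy)-6-iodo-2,4,5-trimethoxyphenol | COc1c(OCc2ccccc2)c(OC)c(OC)c(I)c1O | intermediate
10 | 4-ethynylanisole | C#Cc1ccc(OC)cc1 | starting material
11 | carbon monoxide | [C-]#[O+] | starting material
12 | 1-[4-(benzyloxy)-2-hydroxy-3,5,6-trimethoxyphenyl]-3-(4-methoxyphenyl)prop-2-yn-1-one | COc1ccc(C#CC(=O)c2c(O)c(OC)c(OCc3ccccc3)c(OC)c2OC)cc1 | intermediate
13 | (E)-1-[4-(benzyloxy)-2-hydroxy-3,5,6-trimethoxyphenyl]-3-(diethylamino)-3-(4-methoxyphenyl)prop-2-en-1-one | CCN(CC)/C(=C/C(=O)c1c(O)c(OC)c(OCc2ccccc2)c(OC)c1OC)c1ccc(OC)cc1 | intermediate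
14 | 7-(benzyloxy)-5,6,8-trimethoxy-2-(4-methoxyphenyl)-4H-chromen-4-one | COc1ccc(-c2cc(=O)c3c(OC)c(OC)c(OCc4ccccc4)c(OC)c3o2)cc1 | intermediate
15 | 7-hydroxy-5,6,8-trimethoxy-2-(4-methoxyphenyl)-4H-chromen-4-one | COc1ccc(-c2cc(=O)c3c(OC)c(OC)c(O)c(OC)c3o2)cc1 | target

**Totals**
Total step count: 7. Longest linear sequence: 7 steps (1 → 15).

**Steps most likely to fail**

Step 6. Oxidative addition and CO insertion at the doubly ortho-substituted, very electron-rich C–I bond may be slow. Trapping of the aroylpalladium species by Et2NH (amide formation), loss of iodine by reduction, or carbonyl-free coupling could then take over. The fallback makes the ynone by organomagnesium acylation instead of palladium and CO. It sets out from 9 and comes back at 12, which closes to 14. Phenol 9 is protected (MOMCl, iPr2NEt, CH2Cl2) as 1-(benzyloxy)-4-iodo-2,3,6-trimethoxy-5-(methoxymethoxy)benzene F1. Iodine–magnesium exchange (iPrMgCl·LiCl, THF, −20 °C) should give [4-(benzyloxy)-2,3,5-trimethoxy-6-(methoxymethoxy)phenyl]magnesium chloride F2. Separately, 10 is deprotonated (n-BuLi, THF, −78 °C) to lithium (4-methoxyphenyl)acetylide F3 and quenched with N-methoxy-N-methylcarbamoyl chloride to give N-methoxy-N-methyl-3-(4-methoxyphenyl)prop-2-ynamide F4. Addition of F2 to F4 (Weinreb ketone synthesis, THF, 0 °C) should give 1-[4-(benzyloxy)-2,3,5-trimethoxy-6-(methoxymethoxy)phenyl]-3-(4-methoxyphenyl)prop-2-yn-1-one F5. HCl in MeOH removes the acetal to give 12, and warming in Et2NH/EtOH should close it through 13 to 14.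

Step 5. The pentaoxygenated phenol is a hydroquinone monoether, and the electrophilic iodine source may oxidise it (quinone formation with loss of a methyl group) instead of iodinating carbon. The fallback installs iodine by directed ortho-metalation. It sets out from 8 and comes back at 9. Phenol 8 is protected (MOMCl, iPr2NEt) as 3-(benzyloxy)-1,2,4-trimethoxy-5-(methoxymethoxy)benzene F6. The only ring C–H, flanked by the acetal and a methoxy group, is lithiated (n-BuLi, THF, −40 → 0 °C) to [4-(benzyloxy)-2,3,5-trimethoxy-6-(methoxymethoxy)phenyl]lithium F7. Quenching with I2 gives the iodide F1 already described for step 6, and HCl in MeOH gives 9.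

Step 4. Copper-mediated substitution at the electron-rich bromo phenoxide may be sluggish, with reductive loss of bromine competing. The fallback swaps the roles of the two oxygens, which the symmetry of dibromide 4 allows. It sets out from 7 and comes back at 8. Phenol 7 is methylated (MeI, K2CO3, acetone) to 3-(benzyloxy)-1-bromo-2,4,5-trimethoxybenzene F8. Bromine–lithium exchange (n-BuLi, THF, −78 °C) gives [3-(benzyloxy)-2,4,5-trimethoxyphenyl]lithium F9. B(OMe)3 gives dimethyl [3-(benzyloxy)-2,4,5-trimethoxyphenyl]boronate F10, and AcOH/H2O2 oxidation should give 8, the same compound as from step 4 because the two former bromine positions are equivalent.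

**Further compounds**
F1 | step 6 | 1-(benzyloxy)-4-iodo-2,3,6-trimethoxy-5-(methoxymethoxy)benzene | COCOc1c(I)c(OC)c(OC)c(OCc2ccccc2)c1OC
F2 | step 6 | [4-(benzyloxy)-2,3,5-trimethoxy-6-(methoxymethoxy)phenyl]magnesium chloride | COCOc1c([Mg]Cl)c(OC)c(OC)c(OCc2ccccc2)c1OC
F3 | step 6 | lithium (4-methoxyphenyl)acetylide | [Li]C#Cc1ccc(OC)cc1
F4 | step 6 | N-methoxy-N-methyl-3-(4-methoxyphenyl)prop-2-ynamide | CON(C)C(=O)C#Cc1ccc(OC)cc1
F5 | step 6 | 1-[4-(benzyloxy)-2,3,5-trimethoxy-6-(methoxymethoxy)phenyl]-3-(4-methoxyphenyl)prop-2-yn-1-one | COCOc1c(C(=O)C#Cc2ccc(OC)cc2)c(OC)c(OC)c(OCc2ccccc2)c1OC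
F6 | step 5 | 3-(benzyloxy)-1,2,4-trimethoxy-5-(methoxymethoxy)benzene | COCOc1cc(OC)c(OC)c(OCc2ccccc2)c1OC
F7 | step 5 | [4-(benzyloxy)-2,3,5-trimethoxy-6-(methoxymethoxy)phenyl]lithium | COCOc1c([Li])c(OC)c(OC)c(OCc2ccccc2)c1OC
F8 | step 4 | 3-(benzyloxy)-1-bromo-2,4,5-trimethoxybenzene | COc1cc(Br)c(OC)c(OCc2ccccc2)c1OC
F9 | step 4 | [3-(benzyloxy)-2,4,5-trimethoxyphenyl]lithium | [Li]c1cc(OC)c(OC)c(OCc2ccccc2)c1OC
F10 | step 4 | dimethyl [3-(benzyloxy)-2,4,5-trimethoxyphenyl]boronate | COB(OC)c1cc(OC)c(OC)c(OCc2ccccc2)c1OC
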